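**Strategy**

Ring A is taken apart at C4a–C5 and C8–C8a: the four-carbon run C5–C8, with its methoxy groups on C6 and C7, is dimethyl squarate, and the C4a=C8a carbons are the enol-ether double bond of an enantiopure 2-aryl-dihydropyran (ring C, C2 already set). Heating the squarate adduct opens the cyclobutenone to a dienylketene whose ketene carbon bonds to C4a; tautomerisation then delivers the whole oxygenated ring A as a 5,8-hydroquinone in one operation. The precursor is the 4-hydroxycyclobutenone formed from dimethyl squarate and the C8a-lithiated (2S,4S)-dihydropyran bearing triisopropylsilyl ethers at O4 and O4'. The C8 hydroxyl later becomes the prenyl group through its triflate.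

Key step: step 6

**Remarks on the chemistry**

- Atom labels follow flavan numbering (O1, C2, C3, C4, C4a, C5–C8, C8a, primed B-ring) for all intermediates, including the monocyclic pyrans.
- The sense of induction in step 2 is assigned by analogy with titanium–biaryldiol additions to aryl aldehydes (Si-face attack with the (S)-ligand). If the rotation of 6 shows the opposite sense, the (R)-ligand is used and nothing else changes.
- Both O4 and O4' carry triisopropylsilyl groups: there is no Si–CH3 group for t-BuLi to metalate, the bulky O4 ether shields the neighbouring 5-OH in step 7, and one fluoride step removes both.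
- The carbinol carbon of 12 forms as a mixture of epimers and is drawn without a descriptor, because it becomes aromatic C8.

**Route**

Step 1
Reactants: 1 4-hydroxybenzaldehyde; 2 chlorotriisopropylsilane
Product: 3 4-(triisopropylsilyloxy)benzaldehyde
Conditions: TIPSCl, imidazole, DMF, rt
Reagents that add atoms: chlorotriisopropylsilane (2), CC(C)[Si](Cl)(C(C)C)C(C)C
Why: Imidazole-mediated silylation of a phenol is routine, and the bulky aryl TIPS ether should withstand t-BuLi later without directing ortho-metalation.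

Step 2
Reactants: 3 4-(triisopropylsilyloxy)benzaldehyde; 4 Danishefsky's diene
Product: 6 (S)-2-[4-(triisopropylsilyloxy)phenyl]-2,3-dihydro-4H-pyran-4-one, via silyl aldol adduct 5 (not isolated)
Conditions: (S)-H8-BINOL (22 mol %), Ti(OiPr)4 (20 mol %), 4 Å MS, toluene, 0 °C; then TFA, CH2Cl2, 0 °C
Reagents that add atoms: Danishefsky's diene (4), CO/C=C/C(=C)O[Si](C)(C)C
Why: Catalytic asymmetric hetero-Diels–Alder reaction (Mukaiyama aldol addition, then acid cyclisation with loss of methanol) of an aryl aldehyde with Danishefsky's diene under a titanium–biaryldiol Lewis acid is a standard entry to 2-aryl-dihydropyranones, and the ligand should block the Re face of the aldehyde so that attack on the Si face sets C2 as S.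

Step 3
Reactants: 6 (S)-2-[4-(triisopropylsilyloxy)phenyl]-2,3-dihydro-4H-pyran-4-one
Product: 7 (2S,4S)-2-[4-(triisopropylsilyloxy)phenyl]-3,4-dihydro-2H-pyran-4-ol
Conditions: NaBH4, CeCl3·7H2O, MeOH, −78 °C
Reagents that add atoms: none
Why: Luche 1,2-reduction of the vinylogous ester carbonyl should proceed by axial hydride delivery on the half-chair with the aryl group equatorial, giving the equatorial 2,4-cis alcohol (4S).

Step 4
Reactants: 7 (2S,4S)-2-[4-(triisopropylsilyloxy)phenyl]-3,4-dihydro-2H-pyran-4-ol; 8 triisopropylsilyl trifluoromethanesulfonate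
Product: 9 (2S,4S)-4-(triisopropylsilyloxy)-2-[4-(triisopropylsilyloxy)phenyl]-3,4-dihydro-2H-pyran
Conditions: TIPSOTf, 2,6-lutidine, CH2Cl2, −78 to 0 °C
Reagents that add atoms: triisopropylsilyl trifluoromethanesulfonate (8), CC(C)[Si](OS(=O)(=O)C(F)(F)F)(C(C)C)C(C)C
Why: Silylation with a silyl triflate under buffered, cold conditions is fast on a secondary alcohol and avoids the free acid that would ionise the allylic enol ether (Ferrier-type loss of the C4 oxygen).

Step 5
Reactants: 9 (2S,4S)-4-(triisopropylsilyloxy)-2-[4-(triisopropylsilyloxy)phenyl]-3,4-dihydro-2H-pyran; 10 dimethyl squarate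
Product: 12 4-hydroxy-2,3-dimethoxy-4-{(2S,4S)-4-(triisopropylsilyloxy)-2-[4-(triisopropylsilyloxy)phenyl]-3,4-dihydro-2H-pyran-6-yl}cyclobut-2-en-1-one, via C8a-lithio dihydropyran 11 (not isolated)
Conditions: t-BuLi (2.2 equiv), THF, −78 to 0 °C, then −78 °C; cannula into 10 (1.3 equiv), THF, −78 °C; NH4Cl aq, −78 °C
Reagents that add atoms: dimethyl squarate (10), COC1=C(OC)C(=O)C1=O
Why: Oxygen-directed deprotonation of the enol-ether vinyl C–H, as in the C1-lithiation of silylated glycals, should give the vinyllithium (surplus base is consumed by THF on warming), which adds 1,2 to one carbonyl of the symmetric squarate in a Moore-type squarate addition.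

Step 6
Reactants: 12 4-hydroxy-2,3-dimethoxy-4-{(2S,4S)-4-(triisopropylsilyloxy)-2-[4-(triisopropylsilyloxy)phenyl]-3,4-dihydro-2H-pyran-6-yl}cyclobut-2-en-1-one
Product: 15 (2S,4S)-6,7-dimethoxy-4-(triisopropylsilyloxy)-2-[4-(triisopropylsilyloxy)phenyl]chromane-5,8-diol, via dienylketene 13 (not isolated), via cyclohexadienone 14 (not isolated)
Conditions: degassed toluene (0.02 M), 110 °C, argon (p-xylene, 138 °C if slow); crude product carried on under argon
Reagents that add atoms: none
Why: This is a Moore-type thermal rearrangement of a 4-alkenyl-4-hydroxycyclobutenone, in which conrotatory 4π opening cleaves the bond between the carbinol carbon and the carbonyl carbon and the donor hydroxyl turns outward, so the dihydropyranyl group lies beside the ketene in 13. Disrotatory 6π electrocyclisation across the ketene C=C, the C7=C8 bond and the C8a=C4a enol ether then joins the ketene carbon C5 to the nucleophilic β-carbon C4a and closes the six-membered carbocycle, ring A, as dienone 14. Enolisation of 14 with loss of the C4a hydrogen should give the aromatic 5,8-hydroquinone 15. No stereocentre is created, since C4a is only transiently tetrahedral and the carbinol carbon becomes aromatic C8, while C2 and C4 are spectators. The step needs outward torquoselectivity of the hydroxyl, which its donor character secures, and regiochemistry is not in question because C4a is the only terminus within reach; neutral, oxygen-free conditions are chosen so that the C4 silyl ether does not eliminate and the hydroquinone is not oxidised.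

Step 7
Reactants: 15 (2S,4S)-6,7-dimethoxy-4-(triisopropylsilyloxy)-2-[4-(triisopropylsilyloxy)phenyl]chromane-5,8-diol; 16 N-phenylbis(trifluoromethanesulfonimide)
Product: 17 (2S,4S)-5-hydroxy-6,7-dimethoxy-4-(triisopropylsilyloxy)-2-[4-(triisopropylsilyloxy)phenyl]chroman-8-yl trifluoromethanesulfonate
Conditions: PhNTf2 (1.05 equiv), Et3N, CH2Cl2, 0 °C to rt, argon
Reagents that add atoms: N-phenylbis(trifluoromethanesulfonimide) (16), O=S(=O)(N(c1ccccc1)S(=O)(=O)C(F)(F)F)C(F)(F)F
Why: Phenol triflation with one equivalent of the bulky imide should take the 8-OH, which sits between a methoxy group and the ring oxygen, in preference to the 5-OH, which is buttressed by the peri C4–OTIPS group.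

Step 8
Reactants: 17 (2S,4S)-5-hydroxy-6,7-dimethoxy-4-(triisopropylsilyloxy)-2-[4-(triisopropylsilyloxy)phenyl]chroman-8-yl trifluoromethanesulfonate; 18 prenylboronic acid pinacol ester
Product: 19 (2S,4S)-6,7-dimethoxy-8-(3-methylbut-2-en-1-yl)-4-(triisopropylsilyloxy)-2-[4-(triisopropylsilyloxy)phenyl]chroman-5-ol
Conditions: 18 (1.5 equiv), Pd(OAc)2 (5 mol %), t-BuXPhos (10 mol %), K3PO4 aq, degassed THF, 40 °C
Reagents that add atoms: prenylboronic acid pinacol ester (18), CC(C)=CCB1OC(C)(C)C(C)(C)O1
Why: Suzuki–Miyaura coupling of an aryl triflate with an allylic boronate under a bulky electron-rich biarylphosphine should let the allylpalladium intermediate settle as the less hindered primary σ-allyl before reductive elimination, giving the linear prenyl arene while tolerating the free phenol and the silyl ethers.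

Step 9
Reactants: 19 (2S,4S)-6,7-dimethoxy-8-(3-methylbut-2-en-1-yl)-4-(triisopropylsilyloxy)-2-[4-(triisopropylsilyloxy)phenyl]chroman-5-ol
Product: 20 (2S,4S)-2-(4-hydroxyphenyl)-6,7-dimethoxy-8-(3-methylbut-2-en-1-yl)chromane-4,5-diol
Conditions: TBAF (4 equiv), THF, 0 °C to rt; AcOH quench
Reagents that add atoms: none
Why: Fluoride-mediated desilylation should cleave the aryl ether quickly and the secondary C4 ether more slowly (assisted by the neighbouring 5-phenoxide) at or below room temperature, where neither the prenyl group nor C2 is at risk.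

Step 10
Reactants: 20 (2S,4S)-2-(4-hydroxyphenyl)-6,7-dimethoxy-8-(3-methylbut-2-en-1-yl)chromane-4,5-diol
Product: 21 (2S)-5-hydroxy-2-(4-hydroxyphenyl)-6,7-dimethoxy-8-(3-methylbut-2-en-1-yl)chroman-4-one (target)
Conditions: activated MnO2 (15 equiv), EtOAc, rt
Reagents that add atoms: none
Why: MnO2 oxidation is selective for benzylic alcohols (here further activated by the ortho hydroxyl) and is neutral, so the phenols, the prenyl alkene and the base-sensitive C2 centre of the flavanone should survive.

**Compound list**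

1 | 4-hydroxybenzaldehyde | O=Cc1ccc(O)cc1 | starting material
2 | chlorotriisopropylsilane | CC(C)[Si](Cl)(C(C)C)C(C)C | starting material
3 | 4-(triisopropylsilyloxy)benzaldehyde | O=Cc1ccc(O[Si](C(C)C)(C(C)C)C(C)C)cc1 | intermediate
4 | Danishefsky's diene, (E)-1-methoxy-3-(trimethylsilyloxy)buta-1,3-diene | CO/C=C/C(=C)O[Si](C)(C)C | starting material
5 | (S,E)-1-methoxy-5-[4-(triisopropylsilyloxy)phenyl]-5-(trimethylsilyloxy)pent-1-en-3-one (not isolated) | CO/C=C/C(=O)C[C@H](O[Si](C)(C)C)c1ccc(O[Si](C(C)C)(C(C)C)C(C)C)cc1 | intermediate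
6 | (S)-2-[4-(triisopropylsilyloxy)phenyl]-2,3-dihydro-4H-pyran-4-one | O=C1C=CO[C@H](c2ccc(O[Si](C(C)C)(C(C)C)C(C)C)cc2)C1 | intermediate
7 | (2S,4S)-2-[4-(triisopropylsilyloxy)phenyl]-3,4-dihydro-2H-pyran-4-ol (2,4-cis) | C1=C[C@@H](O)C[C@@H](c2ccc(O[Si](C(C)C)(C(C)C)C(C)C)cc2)O1 | intermediate
8 | triisopropylsilyl trifluoromethanesulfonate | CC(C)[Si](OS(=O)(=O)C(F)(F)F)(C(C)C)C(C)C | starting material
9 | (2S,4S)-4-(triisopropylsilyloxy)-2-[4-(triisopropylsilyloxy)phenyl]-3,4-dihydro-2H-pyran | C1=C[C@@H](O[Si](C(C)C)(C(C)C)C(C)C)C[C@@H](c2ccc(O[Si](C(C)C)(C(C)C)C(C)C)cc2)O1 | intermediate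
10 | dimethyl squarate | COC1=C(OC)C(=O)C1=O | starting material
11 | 6-lithio derivative of 9, lithium on the future C8a (not isolated) | [Li]C1=C[C@@H](O[Si](C(C)C)(C(C)C)C(C)C)C[C@@H](c2ccc(O[Si](C(C)C)(C(C)C)C(C)C)cc2)O1 | intermediate
12 | 4-hydroxy-2,3-dimethoxy-4-{(2S,4S)-4-(triisopropylsilyloxy)-2-[4-(triisopropylsilyloxy)phenyl]-3,4-dihydro-2H-pyran-6-yl}cyclobut-2-en-1-one (carbinol carbon unassigned) | COC1=C(OC)C(O)(C2=C[C@@H](O[Si](C(C)C)(C(C)C)C(C)C)C[C@@H](c3ccc(O[Si](C(C)C)(C(C)C)C(C)C)cc3)O2)C1=O | intermediate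
13 | dienylketene from ring opening of 12, hydroxyl outward (not isolated) | O=C=C(OC)/C(OC)=C(/O)C1=C[C@@H](O[Si](C(C)C)(C(C)C)C(C)C)C[C@@H](c2ccc(O[Si](C(C)C)(C(C)C)C(C)C)cc2)O1 | intermediate
14 | (2S,4S)-8-hydroxy-6,7-dimethoxy-4-(triisopropylsilyloxy)-2-[4-(triisopropylsilyloxy)phenyl]-2,3,4,4a-tetrahydro-5H-chromen-5-one, C4a unassigned (not isolated) | COC1=C(OC)C(O)=C2O[C@H](c3ccc(O[Si](C(C)C)(C(C)C)C(C)C)cc3)C[C@H](O[Si](C(C)C)(C(C)C)C(C)C)C2C1=O | intermediate
15 | (2S,4S)-6,7-dimethoxy-4-(triisopropylsilyloxy)-2-[4-(triisopropylsilyloxy)phenyl]chromane-5,8-diol | COc1c(O)c2c(c(O)c1OC)O[C@H](c1ccc(O[Si](C(C)C)(C(C)C)C(C)C)cc1)C[C@@H]2O[Si](C(C)C)(C(C)C)C(C)C | intermediate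
16 | N-phenylbis(trifluoromethanesulfonimide) | O=S(=O)(N(c1ccccc1)S(=O)(=O)C(F)(F)F)C(F)(F)F | starting material
17 | (2S,4S)-5-hydroxy-6,7-dimethoxy-4-(triisopropylsilyloxy)-2-[4-(triisopropylsilyloxy)phenyl]chroman-8-yl trifluoromethanesulfonate | COc1c(O)c2c(c(OS(=O)(=O)C(F)(F)F)c1OC)O[C@H](c1ccc(O[Si](C(C)C)(C(C)C)C(C)C)cc1)C[C@@H]2O[Si](C(C)C)(C(C)C)C(C)C | intermediate
18 | prenylboronic acid pinacol ester | CC(C)=CCB1OC(C)(C)C(C)(C)O1 | starting material
19 | (2S,4S)-6,7-dimethoxy-8-(3-methylbut-2-en-1-yl)-4-(triisopropylsilyloxy)-2-[4-(triisopropylsilyloxy)phenyl]chroman-5-ol | COc1c(O)c2c(c(CC=C(C)C)c1OC)O[C@H](c1ccc(O[Si](C(C)C)(C(C)C)C(C)C)cc1)C[C@@H]2O[Si](C(C)C)(C(C)C)C(C)C | intermediate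
20 | (2S,4S)-2-(4-hydroxyphenyl)-6,7-dimethoxy-8-(3-methylbut-2-en-1-yl)chromane-4,5-diol | COc1c(O)c2c(c(CC=C(C)C)c1OC)O[C@H](c1ccc(O)cc1)C[C@@H]2O | intermediate
21 | (2S)-5-hydroxy-2-(4-hydroxyphenyl)-6,7-dimethoxy-8-(3-methylbut-2-en-1-yl)chroman-4-one | COc1c(O)c2c(c(CC=C(C)C)c1OC)O[C@H](c1ccc(O)cc1)CC2=O | target

**Step count and risks**

Total step count: 10. Longest linear sequence: 10 steps (from 1 to 21).

Steps most likely to fail:

1. Step 6 (ring expansion). The dienylketene may be diverted before it closes: the free hydroxyl can add to the ketene if rotation is not cleanly outward, the carbinol can rearrange under trace acid before ring opening, and the electron-rich hydroquinone can oxidise during isolation. Fallback: from 12, the tertiary hydroxyl is capped (TMSCl, imidazole, CH2Cl2, 0 °C) to give the 4-(trimethylsilyloxy)cyclobutenone F1. Its thermolysis in degassed p-xylene at 138 °C, a well-established variant of the same ring expansion that has no free hydroxyl, should give the 8-O-trimethylsilyl monoether of the hydroquinone F2, which is also less air-sensitive. Brief methanolysis (cat. K2CO3, degassed MeOH, 0 °C) returns to 15.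

2. Step 8 (prenyl coupling). The allyl fragment may couple through its tertiary carbon to give the 1,1-dimethylallyl isomer, the electron-rich triflate may be hydrolysed by the aqueous base, or oxidative addition next to two ortho oxygens may be slow. Fallback: from 17, Stille coupling with allyltributylstannane (Pd(PPh3)4, LiCl, dioxane, 100 °C), which is neutral and has no regiochemical ambiguity, gives the 8-allyl chromanol F3. Cross-metathesis of F3 with 2-methyl-2-butene (used in excess, second-generation Grubbs catalyst RuCl2(=CHPh)(PCy3)(H2IMes), CH2Cl2, 40 °C) converts allyl into prenyl and returns to 19.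

3. Step 5 (lithiation and squarate addition). Metalation may occur at the wrong site, namely the benzylic, oxygen-bearing C2–H, which would also erode the C2 configuration; lithiation may be incomplete; or surviving t-BuLi may attack the squarate. Fallback: 11 is generated without a deprotonation step. From 9, acid-catalysed hydration of the enol ether (PPh3·HBr cat., wet THF) gives the lactol F4. Oxidation (tetrapropylammonium perruthenate nPr4N[RuO4] cat., NMO, CH2Cl2) gives the δ-lactone F5. O-Phosphorylation of its potassium enolate (KHMDS, (PhO)2P(O)Cl, THF/HMPA, −78 °C) gives the ketene acetal phosphate F6. Palladium-catalysed stannylation (Pd(PPh3)4, Me3SnSnMe3, LiCl, THF, reflux) gives the vinylstannane F7. Tin–lithium exchange (MeLi, THF, −78 °C) then delivers 11 free of excess base for the addition to 10, rejoining the route at 12.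

**Further compounds**

F1 | step 6 | 2,3-dimethoxy-4-(trimethylsilyloxy)-4-{(2S,4S)-4-(triisopropylsilyloxy)-2-[4-(triisopropylsilyloxy)phenyl]-3,4-dihydro-2H-pyran-6-yl}cyclobut-2-en-1-one | COC1=C(OC)C(O[Si](C)(C)C)(C2=C[C@@H](O[Si](C(C)C)(C(C)C)C(C)C)C[C@@H](c3ccc(O[Si](C(C)C)(C(C)C)C(C)C)cc3)O2)C1=O
F2 | step 6 | (2S,4S)-6,7-dimethoxy-4-(triisopropylsilyloxy)-2-[4-(triisopropylsilyloxy)phenyl]-8-(trimethylsilyloxy)chroman-5-ol | COc1c(O)c2c(c(O[Si](C)(C)C)c1OC)O[C@H](c1ccc(O[Si](C(C)C)(C(C)C)C(C)C)cc1)C[C@@H]2O[Si](C(C)C)(C(C)C)C(C)C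
F3 | step 8 | (2S,4S)-8-allyl-6,7-dimethoxy-4-(triisopropylsilyloxy)-2-[4-(triisopropylsilyloxy)phenyl]chroman-5-ol | COc1c(O)c2c(c(CC=C)c1OC)O[C@H](c1ccc(O[Si](C(C)C)(C(C)C)C(C)C)cc1)C[C@@H]2O[Si](C(C)C)(C(C)C)C(C)C
F4 | step 5 | (4S,6S)-4-(triisopropylsilyloxy)-6-[4-(triisopropylsilyloxy)phenyl]tetrahydro-2H-pyran-2-ol (anomeric mixture) | OC1C[C@@H](O[Si](C(C)C)(C(C)C)C(C)C)C[C@@H](c2ccc(O[Si](C(C)C)(C(C)C)C(C)C)cc2)O1
F5 | step 5 | (4S,6S)-4-(triisopropylsilyloxy)-6-[4-(triisopropylsilyloxy)phenyl]tetrahydro-2H-pyran-2-one | O=C1C[C@@H](O[Si](C(C)C)(C(C)C)C(C)C)C[C@@H](c2ccc(O[Si](C(C)C)(C(C)C)C(C)C)cc2)O1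
F6 | step 5 | (2S,4S)-4-(triisopropylsilyloxy)-2-[4-(triisopropylsilyloxy)phenyl]-3,4-dihydro-2H-pyran-6-yl diphenyl phosphate | O=P(Oc1ccccc1)(Oc1ccccc1)OC1=C[C@@H](O[Si](C(C)C)(C(C)C)C(C)C)C[C@@H](c2ccc(O[Si](C(C)C)(C(C)C)C(C)C)cc2)O1
F7 | step 5 | trimethyl{(2S,4S)-4-(triisopropylsilyloxy)-2-[4-(triisopropylsilyloxy)phenyl]-3,4-dihydro-2H-pyran-6-yl}stannane | C[Sn](C)(C)C1=C[C@@H](O[Si](C(C)C)(C(C)C)C(C)C)C[C@@H](c2ccc(O[Si](C(C)C)(C(C)C)C(C)C)cc2)O1
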